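**The question turned.** The constants put coupling at 0.0087 L² mol⁻² s⁻¹ and quench at 0.0018 L mol⁻¹ s⁻¹, so I asked what the given numbers would have to say for target to beat starting material.

- cedar: starting material 0.45 M; coupling partner 0.450 M; second substrate 2.25 M; protic impurity 0.0450 M; free catalyst 15 mM; time 4.0 h
- ash: starting material 0.45 M; coupling partner 0.450 M; second substrate 2.25 M; protic impurity 0.0450 M; free catalyst 10 mM; time 4.0 h

    2 free catalyst → spent catalyst (k1 = 0.0013 L mol⁻¹ s⁻¹)
    2 second substrate → self-condensation product (k2 = 4.6 × 10⁻⁶ L mol⁻¹ s⁻¹)
    starting material + protic impurity → quenched substrate (k3 = 0.0018 L mol⁻¹ s⁻¹)
    starting material + coupling partner + free catalyst → free catalyst + target (k4 = 0.0087 L² mol⁻² s⁻¹)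
    second substrate + coupling partner + free catalyst → free catalyst + second product (k5 = 6.0 × 10⁻⁴ L² mol⁻² s⁻¹)

- which of these there is most of at the end, counted by the starting material in it, cedar (starting material / target)
- which of these there is most of at the end, counted by the starting material in it, ash (starting material / target)
- how much there is at the end of the one of these that leads, in percent of the starting material charged: cedar
- how much there is at the end of the one of these that leads, in percent of the starting material charged: ash

- for a step with 2 of a species take k times the square, and two of it per event
- run time (cedar): 4.0 h

**One molecule.** In ash, a starting-material molecule began with odds of 0.483 for coupling against quench. The protic impurity's lifetime against charged starting material is about 0.343 h, so in both flasks I wrote off one starting material per impurity, which left 405 mM in my reckoning. Coupling partner stands near that level and falls alongside it, so I set the two equal.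

**Coupling number.** Free catalyst dies in pairs, so its exposure over the run is the logarithm of one plus twice its decay constant times charge times time, over twice that constant. The coupling number is the coupling constant times the surviving starting material times that exposure. With the two set equal, the survivors' share left is one over one plus this number, so on this reckoning target leads once it passes one. Cedar stood at 0.604 and ash at 0.431. My call for cedar was starting material at 56.1%, and for ash starting material at 62.9%.

**The forecast.** It named starting material for cedar at 55.5% and starting material for ash at 62%: “Unreacted starting material therefore leads in both runs”.

**The flasks.** Cedar ended with starting material at 55.5% and target at 34.5%; ash ended with 61.8% and 28.2%.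

**The catalyst gap.** The difference in free catalyst charge was the main reason cedar's starting material ended below ash's: with that difference taken away, cedar's starting material at the end went from 55.5% to 61.8%. Read back from its end value, cedar's coupling number was 0.622, still under one. A neighbour of ash charged with 0.11 M of protic impurity had a number of 0.362, and it ended with starting material at 50.8% against target at 24.8%.

(The constants are made up; the rest is arithmetic.)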